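The flask holds 0.050 M of starting material, 0.0500 M of second substrate and 2.5 mM of free catalyst, and the north-east run differs from it by having half the starting material.

| flask | starting material | second substrate | free catalyst | remark |
|---|---|---|---|---|
| north-east | 0.025 M | 0.050 M | 2.5 mM | run made earlier |
| north | 0.10 M | 0.050 M | 2.5 mM | run made earlier |
| south-west | 0.050 M | 0.075 M | 2.5 mM | run made earlier |
| flask | 0.050 M | 0.0500 M | 2.5 mM |  |

| north-east: time / h | north-east: target / % | north: time / h | north: target / % | south-west: time / h | south-west: target / % |
|---|---|---|---|---|---|
| 1.00 | 27.6 | 4.00 | 65.2 | 4.00 | 62.1 |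
| 2.50 | 53.0 | 8.00 | 85.1 | 8.00 | 84.4 |
| 6.00 | 77.7 | 10.0 | 90.5 | 10.0 | 90.6 |
| 15.0 | 97.4 | 15.0 | 96.1 | 15.0 | 97.4 |

(readings scatter by 1 percentage point)

- reactions considered so far: second substrate + free catalyst <-> catalyst intermediate B; catalyst intermediate A -> free catalyst + target; catalyst intermediate B -> free catalyst + second product; starting material + free catalyst <-> catalyst intermediate A; 2 free catalyst <-> resting dimer
- no earlier run changes the charge of free catalyst; that part of a forecast is a guess

* apparent order in free catalyst when 50% of the starting material are converted (percent change of the rate of making target for one percent more free catalyst charged)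

The north-east run and the north run end close together at 15.0 h, at 97.4% and 96.1% target, so I let the flask keep the north-east clock. On that clock I count half-lives of the starting material: tE runs from the start to the 2.50 h reading, and tL from there to the last reading.

tE = 2.30 h

tL = 2.99 h

The later half-life is longer, so the north-east run slows beyond first order. I call a = tE/tL the activity kept, which is 0.767 here. The flask should therefore have 5.28% of its starting material left at 12.0 h.

As a crude reckoning, I read the lost part d = 1 − a as catalyst parked in the resting dimer, an off-cycle resting state. A dimer forms with the square of free catalyst, which gives the order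

n = 1/(1 + d) = 1/(2 − a) = 0.811

The forecast gives 0.75, noting “The runs hold catalyst fixed, so they do not reveal how much dimer exists”, and my figure is higher.

The flask gives 0.84.

    second substrate + free catalyst ⇌ catalyst intermediate B (K = 13.0 M⁻¹, k = 0.290 M⁻¹ s⁻¹)
    catalyst intermediate A → free catalyst + target (k = 0.0340 s⁻¹)
    catalyst intermediate B → free catalyst + second product (k = 9.20 × 10⁻⁴ s⁻¹)
    starting material + free catalyst ⇌ catalyst intermediate A (K = 100 M⁻¹, k = 0.0720 M⁻¹ s⁻¹)
    2 free catalyst ⇌ resting dimer (K = 780 M⁻¹, k = 0.0640 M⁻¹ s⁻¹)

In the flask, the step from starting material + free catalyst to catalyst intermediate A has 83% of its turnover behind it by 6.00 h, while the resting dimer grows from 28.4% of the catalyst at 1.20 h to 46.4% at 6.00 h. The starting material in the flask then falls to 5.6% at 12.0 h, with 62% of the second substrate left and the resting dimer at 49.6%. Counted from the flask's half mark at 2.44 h, a is 0.801, so n = 0.834; the north run, split at its 4.00 h reading, keeps 0.754, so n = 0.803.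

(The readings are simulated from invented constants; noise was put on by code.)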